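The readings stem from a simulated flask with constants of no real substance; scatter was added.

The operator set up Friday's, Tuesday's and Monday's flasks, and I had the autumn and summer runs to go on.

| flask | substrate | partner | remark | time |
|---|---|---|---|---|
| autumn | 0.064 M | 1.4 equiv | run made earlier |  |
| summer | 0.064 M | 1.9 equiv | run made earlier |  |
| Friday's | 0.064 M | 1.20 equiv |  | 15 min |
| Tuesday's | 0.064 M | 1.60 equiv |  | 15 min |
| Monday's | 0.064 M | 2.00 equiv |  | 15 min |

| run | time / min | intermediate B / % | target / % | intermediate A / % | side product A / % | substrate / % |
|---|---|---|---|---|---|---|
| autumn | 1.33 | 1.0 | 0 | 2.8 | 1.8 | 91.8 |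
| autumn | 2.50 | 2.2 | 0 | 7.9 | 5.9 | 87.3 |
| autumn | 4.00 | 4.0 | 0 | 8.9 | 8.3 | 79.8 |
| autumn | 8.00 | 10.7 | 0 | 10.4 | 14.5 | 64.9 |
| autumn | 15.0 | 17.8 | 1.0 | 11.1 | 21.1 | 46.5 |
| summer | 1.33 | 0.7 | 0 | 5.7 | 2.8 | 90.3 |
| summer | 4.00 | 4.9 | 0 | 11.1 | 11.0 | 71.9 |
| summer | 8.00 | 14.7 | 0 | 14.8 | 17.5 | 52.8 |
| summer | 10.0 | 14.5 | 0 | 13.8 | 20.5 | 46.3 |
| summer | 15.0 | 23.8 | 0 | 9.8 | 25.7 | 34.3 |

(readings scatter by 1 percentage point)

- the earlier runs were read with a standard deviation of 1 percentage point

- which of these there is most of at the end, counted by the substrate in it, Friday's (intermediate A / side product A / substrate / intermediate B)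
- which of these there is most of at the end, counted by the substrate in it, Tuesday's (intermediate A / side product A / substrate / intermediate B)
- which of these there is most of at the end, counted by the substrate in it, Monday's (intermediate A / side product A / substrate / intermediate B)
- final amount of the leader among these, as a percentage of the substrate charged, in Friday's
- final amount of the leader among these, as a percentage of the substrate charged, in Tuesday's
- final amount of the leader among these, as a percentage of the substrate charged, in Monday's

I ran the flask through in slow motion. In the first instants, at 1.33 min, the autumn run held 91.8% substrate, with intermediate A at 2.8% and side product A at 1.8% appearing side by side. In the middle, intermediate A in the autumn run crept from 8.9% at 4.00 min to 10.4% at 8.00 min, while intermediate B went from 4.0% to 10.7%; I read that as intermediate A feeding intermediate B. At 15.0 min the autumn run read 46.5% substrate, 21.1% side product A and 17.8% intermediate B, with target at 1.0%. What mattered next was the gap at the top: in the summer run at 15.0 min substrate read 8.6 points above side product A, against a scatter of 1 point.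

So I needed the substrate's fall. I let each substrate consume one partner, a second-order loss in fractions of the charge. With the excess of partner over substrate in equivalents, the fraction left is that excess divided by (equivalents times exp(excess times clock), less one). Inverted at 15.0 min, this gave 0.711 for the autumn run and 0.717 for the summer run. Their mean, 0.714, is the clock, the rate constant times the substrate charge times the minutes run. It gave me 52.1% substrate for Friday's flask, 41.2% for Tuesday's and 32.4% for Monday's.

The forecast named substrate, substrate and substrate as leaders, at 52%, 41% and 32.5%, “though with the smallest margin on Monday”. Its Monday figure stands slightly above mine.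

The flasks gave substrate at 52.1% on Friday's, substrate at 41.4% on Tuesday's and substrate at 32.8% on Monday's, where side product A reached 25.4%.

    substrate + partner → intermediate A (k = 0.439 /M/min)
    substrate + partner → side product A (k = 0.276 /M/min)
    intermediate A → intermediate B (k = 0.175 /min)
    partner + intermediate B → intermediate C (k = 0.138 /M/min)
    intermediate C ⇌ intermediate D (K = 1.13, k = 0.229 /min)
    intermediate C → target (k = 0.0140 /min)
    substrate + intermediate B → side product B (k = 0.270 /M/min)
    intermediate B → decomposed reagent (k = 0.0158 /min)

In Tuesday's flask, substrate was used by the step to intermediate A 1.6 times as fast as by the step to side product A at the start, and 1.6 times at 15.0 min. Its loss was divided, and 22.1% side product A stood below 41.4% substrate. Read back from that flask, the clock is 0.709, against my 0.714. Stretched to 25 min, my clock gives 26.5% substrate, and Tuesday's flask left that long held 26.0%, behind side product A at 27.5%.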